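A direct plan would build ring A first: 3,5-dimethoxyphenol would be prenylated between its methoxy groups, formylated and capped to give the prenylated 2,4-dimethoxy-6-(methoxymethoxy)benzaldehyde A1.
A1 would be condensed with 2,4-di(isopropoxy)acetophenone, the chalcone epoxidised to the trans-epoxy ketone A2, and acid would then have to turn A2 into the 2-aryl-3-formylbenzofuran before a last ether cleavage.
The weakest step would be that acid cascade (aroyl shift, acetal loss, cyclodehydration): the combination is without precedent, the furan could as well close on the aldehyde to give a 3-aroylbenzofuran, and strong acid would meet the prenyl alkene.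
The second would be the closing BCl3 dealkylation, which would have to tell two methyl ethers apart by chelation alone and would free a phenol next to the prenyl group (chroman formation) on the most valuable material.
The third would be the protecting-group traffic (silyl on and off, acetal on, two isopropyl ethers on), four operations that would form no skeletal bond.

Plan of the new route:
The retrosynthesis cuts ring A itself, at C7–C7a, C6–C7, C4–C5 and C3a–C4, into a 2-(diazoacetyl)furan that already carries ring B and the masked formyl group, and the ynol ether 1-methoxy-5-methylhex-4-en-1-yne.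
The rings therefore arise in the order furan (bought as furan-3-carbaldehyde), ring B (joined to C2 by Negishi coupling), ring A last, in one ketene–alkyne benzannulation.
Two features of the target allow this: C7a carries the ring oxygen O1, so the furan carbon that bears the ketene has only one carbon neighbour (the future C3a) and ring A can close in one direction only; and C4–OH, C5–prenyl, C6–OMe, C7–H is exactly the sequence in which a ketene carbonyl, the two carbons of a methoxyalkyne and a diazo carbon end up.
No furan ring has to be closed, the 4-hydroxyl and the 6-methyl ether are born different, the prenyl group never meets a Lewis acid, and the only protecting groups are two silyl ethers and one acetal, removed by dilute acid and fluoride.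

Key step: step 7

Remark on the chemistry: 2-(furan-3-yl)-1,3-dioxolane is assumed to be lithiated at C2 (between the ring oxygen and the acetal), as its thiophene analogue is; the fallback to step 3 does not depend on this.

**Step 1**
Reactants: 1 furan-3-carbaldehyde
Product: 2 2-(furan-3-yl)-1,3-dioxolane
Conditions: ethylene glycol (1.5 eq), PPTS (5 mol%), toluene, Dean–Stark, reflux
Reagents that add atoms: ethane-1,2-diol (ethylene glycol), OCCO
Why: Acid-catalysed acetalisation with azeotropic removal of water; the dioxolane masks the future C3 formyl group through all basic, organometallic and ketene steps and should direct the first lithiation to C2.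

**Step 2**
Reactants: 3 4-bromobenzene-1,3-diol
Product: 4 [(4-bromo-1,3-phenylene)bis(oxy)]bis[tri(propan-2-yl)silane]
Conditions: TIPSCl (2.4 eq), imidazole (5 eq), DMF, rt → 40 °C
Reagents that add atoms: chlorotri(propan-2-yl)silane (TIPSCl), CC(C)[Si](Cl)(C(C)C)C(C)C
Why: Imidazole-promoted O-silylation; the bulky silyl ethers tolerate butyllithium, LiN(SiMe3)2, light and 80 °C, do not direct ortho-metalation on ring B and leave with fluoride at the end.

**Step 3**
Reactants: 2 2-(furan-3-yl)-1,3-dioxolane; 4 [(4-bromo-1,3-phenylene)bis(oxy)]bis[tri(propan-2-yl)silane]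
Product: 7 2-{2-[2,4-bis(triisopropylsilyloxy)phenyl]furan-3-yl}-1,3-dioxolane, via 2-furyllithium 5 (not isolated), via furylzinc chloride 6 (not isolated)
Conditions: 2 (1.3 eq), n-BuLi (1.25 eq), THF, −78 → −30 °C; ZnCl2 (1.3 eq), → rt; 4 (1.0 eq), Pd2(dba)3 (2 mol%), XPhos (8 mol%), 60 °C
Reagents that add atoms: none
Why: Acetal-directed α-lithiation at C2, transmetalation to zinc and Negishi cross-coupling with the hindered, electron-rich aryl bromide under zerovalent palladium with a bulky biarylphosphine should form the C2–C1′ bond between the furan and ring B.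

**Step 4**
Reactants: 7 2-{2-[2,4-bis(triisopropylsilyloxy)phenyl]furan-3-yl}-1,3-dioxolane
Product: 9 1-{5-[2,4-bis(triisopropylsilyloxy)phenyl]-4-(1,3-dioxolan-2-yl)furan-2-yl}ethan-1-one, via 5-furyllithium 8 (not isolated)
Conditions: n-BuLi (1.1 eq), THF, −78 °C, 1 h; MeC(O)N(OMe)Me (1.5 eq), −78 → 0 °C; aq NH4Cl
Reagents that add atoms: N-methoxy-N-methylacetamide, CC(=O)N(C)OC
Why: Lithiation of the only remaining furan α-position (C5) followed by Weinreb ketone synthesis, whose stable tetrahedral chelate prevents over-addition and enolisation of the methyl ketone.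

**Step 5**
Reactants: 9 1-{5-[2,4-bis(triisopropylsilyloxy)phenyl]-4-(1,3-dioxolan-2-yl)furan-2-yl}ethan-1-one
Product: 11 1-{5-[2,4-bis(triisopropylsilyloxy)phenyl]-4-(1,3-dioxolan-2-yl)furan-2-yl}-2-diazoethan-1-one, via trifluoroacetyl ketone 10 (not isolated)
Conditions: LiN(SiMe3)2 (1.1 eq), THF, −78 °C; CF3CO2CH2CF3 (1.2 eq), 10 min; then p-ABSA (1.5 eq), Et3N (1.5 eq), H2O (1 eq), MeCN, rt
Reagents that add atoms: 4-acetamidobenzenesulfonyl azide (p-ABSA), CC(=O)Nc1ccc(cc1)S(=O)(=O)N=[N+]=[N-]; 2,2,2-trifluoroethyl trifluoroacetate, O=C(OCC(F)(F)F)C(F)(F)F (its trifluoroacetyl group is present in 10 only)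
Why: Detrifluoroacetylative diazo transfer, in which the kinetic enolate is C-trifluoroacetylated, the activated 1,3-diketone takes the diazo group from the sulfonyl azide and the trifluoroacetyl group leaves as the N-acylsulfonamide; it is the standard answer where direct diazo transfer to a methyl ketone fails.

**Step 6**
Reactants: 12 2-chloro-1,1-dimethoxyethane
Product: 14 1-methoxy-5-methylhex-4-en-1-yne, via sodium methoxyacetylide 13 (not isolated)
Conditions: NaNH2 (3.0 eq), liq. NH3, −40 °C; prenyl bromide (0.9 eq), −40 → −33 °C; NH4Cl, pentane; distilled from K2CO3 under reduced pressure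
Reagents that add atoms: 1-bromo-3-methylbut-2-ene (prenyl bromide), CC(C)=CCBr
Why: Twofold elimination (MeOH, then HCl) from the chloroacetal by sodium amide gives the alkoxyacetylide, which is alkylated in situ at the primary allylic carbon (SN2), as in the classical preparation of 1-alkoxy-1-alkynes; a methyl ynol ether has no β-hydrogen on its O-alkyl group and so cannot fragment to a ketene at 80 °C.

**Step 7**
Reactants: 11 1-{5-[2,4-bis(triisopropylsilyloxy)phenyl]-4-(1,3-dioxolan-2-yl)furan-2-yl}-2-diazoethan-1-one; 14 1-methoxy-5-methylhex-4-en-1-yne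
Product: 19 2-[2,4-bis(triisopropylsilyloxy)phenyl]-3-(1,3-dioxolan-2-yl)-6-methoxy-5-(3-methylbut-2-en-1-yl)-1-benzofuran-4-ol, via furylketene 15 (not isolated), via cyclobutenone 16 (not isolated), via dienylketene 17 (not isolated), via cyclohexadienone 18 (not isolated)
Conditions: 14 (2.5 eq), ClCH2CH2Cl (0.2 M, degassed), hν (λ > 300 nm, Pyrex), rt; then 80 °C, dark, 3 h
Reagents that add atoms: none
Why: Photochemical Wolff rearrangement of 11 gives furylketene 15, which adds in a regioselective [2+2] cycloaddition to the electron-rich alkyne 14 (ketene carbonyl carbon to the alkyne carbon remote from oxygen) to give the 3-methoxycyclobutenone 16; reversible four-electron electrocyclic opening (by light or at 80 °C) gives dienylketene 17, whose six-electron electrocyclisation onto furan C3 and tautomerisation of dienone 18 give phenol 19. The closest known reaction is the Danheiser benzannulation in its diazo ketone form, which is established for aryl and hetaryl diazomethyl ketones with heteroatom-substituted alkynes such as alkoxy- and silyloxyalkynes. Ring A is closed by the six-electron electrocyclisation (C3a–C4 bond), after C7–C7a has formed in the Wolff shift and C4–C5 and C6–C7 in the [2+2] step. No stereocentre remains, since the sp3 carbons of 16 and 18 are racemic and both become aromatic. The step needs regiocontrol in the cycloaddition, which the polarisation of the ynol ether secures (OH at C4, prenyl at C5, OMe at C6, H at C7), and a single site of closure, which is given because the ketene-bearing furan carbon has O1 as its only other ring neighbour. The ynol ether, used in excess, should consume the ketene far faster than the trisubstituted prenyl alkene or the acetal does, and only the geometric isomer of 17 that can cyclise is drained irreversibly from the cyclobutenone equilibrium.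

**Step 8**
Reactants: 19 2-[2,4-bis(triisopropylsilyloxy)phenyl]-3-(1,3-dioxolan-2-yl)-6-methoxy-5-(3-methylbut-2-en-1-yl)-1-benzofuran-4-ol
Product: 21 2-(2,4-dihydroxyphenyl)-4-hydroxy-6-methoxy-5-(3-methylbut-2-en-1-yl)-1-benzofuran-3-carbaldehyde, via silylated aldehyde 20 (not isolated)
Conditions: 1 M aq HCl/THF (1:5), rt; extractive work-up; then TBAF (2.5 eq), AcOH (2.5 eq), THF, 0 °C
Reagents that add atoms: water, O
Why: Dilute aqueous acid hydrolyses the dioxolane of the electron-rich hetaryl aldehyde first, while the ring-B oxygens are still silylated and cannot trap the oxocarbenium ion, and buffered fluoride then cleaves both aryl silyl ethers; neither stage should be acidic enough to cyclise the prenyl group onto the 4-hydroxyl group, and no stereocentre is involved.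

**Compound list**
1 | furan-3-carbaldehyde | O=Cc1ccoc1 | starting material
2 | 2-(furan-3-yl)-1,3-dioxolane | C1COC(O1)c1ccoc1 | intermediate
3 | 4-bromobenzene-1,3-diol | Oc1ccc(Br)c(O)c1 | starting material
4 | [(4-bromo-1,3-phenylene)bis(oxy)]bis[tri(propan-2-yl)silane] | Brc1ccc(O[Si](C(C)C)(C(C)C)C(C)C)cc1O[Si](C(C)C)(C(C)C)C(C)C | intermediate
5 | [3-(1,3-dioxolan-2-yl)furan-2-yl]lithium | [Li]c1occc1C1OCCO1 | intermediate
6 | chloro[3-(1,3-dioxolan-2-yl)furan-2-yl]zinc | Cl[Zn]c1occc1C1OCCO1 | intermediate
7 | 2-{2-[2,4-bis(triisopropylsilyloxy)phenyl]furan-3-yl}-1,3-dioxolane | C1COC(O1)c1ccoc1-c1ccc(O[Si](C(C)C)(C(C)C)C(C)C)cc1O[Si](C(C)C)(C(C)C)C(C)C | intermediate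
8 | {5-[2,4-bis(triisopropylsilyloxy)phenyl]-4-(1,3-dioxolan-2-yl)furan-2-yl}lithium | [Li]c1cc(C2OCCO2)c(-c2ccc(O[Si](C(C)C)(C(C)C)C(C)C)cc2O[Si](C(C)C)(C(C)C)C(C)C)o1 | intermediate
9 | 1-{5-[2,4-bis(triisopropylsilyloxy)phenyl]-4-(1,3-dioxolan-2-yl)furan-2-yl}ethan-1-one | CC(=O)c1cc(C2OCCO2)c(-c2ccc(O[Si](C(C)C)(C(C)C)C(C)C)cc2O[Si](C(C)C)(C(C)C)C(C)C)o1 | intermediate
10 | 1-{5-[2,4-bis(triisopropylsilyloxy)phenyl]-4-(1,3-dioxolan-2-yl)furan-2-yl}-4,4,4-trifluorobutane-1,3-dione (present as its lithium enolate) | O=C(CC(=O)C(F)(F)F)c1cc(C2OCCO2)c(-c2ccc(O[Si](C(C)C)(C(C)C)C(C)C)cc2O[Si](C(C)C)(C(C)C)C(C)C)o1 | intermediate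
11 | 1-{5-[2,4-bis(triisopropylsilyloxy)phenyl]-4-(1,3-dioxolan-2-yl)furan-2-yl}-2-diazoethan-1-one | [N-]=[N+]=CC(=O)c1cc(C2OCCO2)c(-c2ccc(O[Si](C(C)C)(C(C)C)C(C)C)cc2O[Si](C(C)C)(C(C)C)C(C)C)o1 | intermediate
12 | 2-chloro-1,1-dimethoxyethane | COC(CCl)OC | starting material
13 | sodium methoxyacetylide (sodium 2-methoxyethyn-1-ide) | [Na]C#COC | intermediate
14 | 1-methoxy-5-methylhex-4-en-1-yne | COC#CCC=C(C)C | intermediate
15 | 2-{5-[2,4-bis(triisopropylsilyloxy)phenyl]-4-(1,3-dioxolan-2-yl)furan-2-yl}ethen-1-one (furylketene) | O=C=Cc1cc(C2OCCO2)c(-c2ccc(O[Si](C(C)C)(C(C)C)C(C)C)cc2O[Si](C(C)C)(C(C)C)C(C)C)o1 | intermediate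
16 | rac-4-{5-[2,4-bis(triisopropylsilyloxy)phenyl]-4-(1,3-dioxolan-2-yl)furan-2-yl}-3-methoxy-2-(3-methylbut-2-en-1-yl)cyclobut-2-en-1-one (racemate) | COC1=C(CC=C(C)C)C(=O)C1c1cc(C2OCCO2)c(-c2ccc(O[Si](C(C)C)(C(C)C)C(C)C)cc2O[Si](C(C)C)(C(C)C)C(C)C)o1 | intermediate
17 | (3E)-4-{5-[2,4-bis(triisopropylsilyloxy)phenyl]-4-(1,3-dioxolan-2-yl)furan-2-yl}-3-methoxy-2-(3-methylbut-2-en-1-yl)buta-1,3-dien-1-one (furyl cis to the ketene-bearing carbon) | O=C=C(CC=C(C)C)/C(OC)=C\c1cc(C2OCCO2)c(-c2ccc(O[Si](C(C)C)(C(C)C)C(C)C)cc2O[Si](C(C)C)(C(C)C)C(C)C)o1 | intermediate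
18 | rac-2-[2,4-bis(triisopropylsilyloxy)phenyl]-3-(1,3-dioxolan-2-yl)-6-methoxy-5-(3-methylbut-2-en-1-yl)-1-benzofuran-4(3aH)-one (racemate) | COC1=C(CC=C(C)C)C(=O)C2C(C3OCCO3)=C(c3ccc(O[Si](C(C)C)(C(C)C)C(C)C)cc3O[Si](C(C)C)(C(C)C)C(C)C)OC2=C1 | intermediate
19 | 2-[2,4-bis(triisopropylsilyloxy)phenyl]-3-(1,3-dioxolan-2-yl)-6-methoxy-5-(3-methylbut-2-en-1-yl)-1-benzofuran-4-ol | COc1cc2oc(-c3ccc(O[Si](C(C)C)(C(C)C)C(C)C)cc3O[Si](C(C)C)(C(C)C)C(C)C)c(C3OCCO3)c2c(O)c1CC=C(C)C | intermediate
20 | 2-[2,4-bis(triisopropylsilyloxy)phenyl]-4-hydroxy-6-methoxy-5-(3-methylbut-2-en-1-yl)-1-benzofuran-3-carbaldehyde | COc1cc2oc(-c3ccc(O[Si](C(C)C)(C(C)C)C(C)C)cc3O[Si](C(C)C)(C(C)C)C(C)C)c(C=O)c2c(O)c1CC=C(C)C | intermediate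
21 | 2-(2,4-dihydroxyphenyl)-4-hydroxy-6-methoxy-5-(3-methylbut-2-en-1-yl)-1-benzofuran-3-carbaldehyde | COc1cc2oc(-c3ccc(O)cc3O)c(C=O)c2c(O)c1CC=C(C)C | target

**Step count and risks**
Total: 8 steps. Longest linear sequence: 6 steps (steps 1, 3, 4, 5, 7, 8, from furan-3-carbaldehyde); steps 2 and 6 make the two side fragments.

The three steps most likely to fail, in order of risk:

First, step 7, the key step. The photochemical stage may stall or degrade the light-absorbing arylfuran, and the ketene may be lost by dimerisation or by O-acylation of the product phenol instead of adding to the alkyne. The fallback for step 7 generates the same ketene thermally, without light; it sets out from 11 and comes back to the route at 19. A silver-catalysed Wolff rearrangement of 11 in wet THF (PhCO2Ag cat., Et3N, dark) would give {5-[2,4-bis(triisopropylsilyloxy)phenyl]-4-(1,3-dioxolan-2-yl)furan-2-yl}acetic acid F1 as the homologated acid. 1-Chloro-N,N,2-trimethylprop-1-en-1-amine in CH2Cl2 at 0 °C would convert F1 under neutral conditions into {5-[2,4-bis(triisopropylsilyloxy)phenyl]-4-(1,3-dioxolan-2-yl)furan-2-yl}acetyl chloride F2 without touching the acetal or the silyl ethers. Slow addition of F2 to 14 and iPr2NEt in toluene at 80 °C would form ketene 15 by dehydrochlorination, and the same cycloaddition and electrocyclic cascade would give 19.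

Second, step 3. Metalation may be unselective between C2 and C5 of the furan, and oxidative addition of the hindered ortho-silyloxy aryl bromide may be so slow that the furylzinc reagent is lost by protonation or homocoupling. The fallback for step 3 takes the regiochemistry from a halide pattern instead of from directed metalation; it sets out from 4 and comes back to the route at 7. Miyaura borylation of 4 (B2pin2, PdCl2(dppf), KOAc, dioxane, 90 °C) would give 2-[2,4-bis(triisopropylsilyloxy)phenyl]-4,4,5,5-tetramethyl-1,3,2-dioxaborolane F3 as the ring-B donor. Suzuki coupling of F3 (Pd(PPh3)4, K3PO4, dioxane/H2O, 80 °C) at the more reactive α-bromide of commercial 2,3-dibromofuran F4 would give 3-bromo-2-[2,4-bis(triisopropylsilyloxy)phenyl]furan F5 with the β-bromide intact. Bromine–lithium exchange on F5 (n-BuLi, Et2O, −78 °C) and quenching with DMF would give 2-[2,4-bis(triisopropylsilyloxy)phenyl]furan-3-carbaldehyde F6 as the free aldehyde, and acetalisation of F6 with ethylene glycol and PPTS in toluene would give 7.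

Third, step 6. The skipped enyne may isomerise under amide base to a conjugated enyne or allene, prenyl bromide may be consumed by ammonolysis or elimination, and the volatile, acid-sensitive ynol ether may be lost on isolation. The fallback for step 6 makes the acetylide by elimination and halogen–lithium exchange in ether solvents and allylates it under copper catalysis, without ammonia or amide base; it sets out not from 12 but from commercial trichloroethene F7 and comes back to the route at 14. KOMe in THF would convert F7 into (E)-1,2-dichloro-1-methoxyethene F8 by elimination and readdition of methoxide. n-BuLi (2.1 eq, Et2O/THF, −78 → −40 °C) would turn F8 into lithium methoxyacetylide F9 by elimination and chlorine–lithium exchange, and CuI (10 mol%) and prenyl bromide (−40 → 0 °C) would allylate F9 to give 14.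

**Further compounds**
F1 | step 7 | {5-[2,4-bis(triisopropylsilyloxy)phenyl]-4-(1,3-dioxolan-2-yl)furan-2-yl}acetic acid | OC(=O)Cc1cc(C2OCCO2)c(-c2ccc(O[Si](C(C)C)(C(C)C)C(C)C)cc2O[Si](C(C)C)(C(C)C)C(C)C)o1
F2 | step 7 | {5-[2,4-bis(triisopropylsilyloxy)phenyl]-4-(1,3-dioxolan-2-yl)furan-2-yl}acetyl chloride | ClC(=O)Cc1cc(C2OCCO2)c(-c2ccc(O[Si](C(C)C)(C(C)C)C(C)C)cc2O[Si](C(C)C)(C(C)C)C(C)C)o1
F3 | step 3 | 2-[2,4-bis(triisopropylsilyloxy)phenyl]-4,4,5,5-tetramethyl-1,3,2-dioxaborolane | CC(C)[Si](Oc1ccc(B2OC(C)(C)C(C)(C)O2)c(O[Si](C(C)C)(C(C)C)C(C)C)c1)(C(C)C)C(C)C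
F4 | step 3 | 2,3-dibromofuran | Brc1ccoc1Br
F5 | step 3 | 3-bromo-2-[2,4-bis(triisopropylsilyloxy)phenyl]furan | Brc1ccoc1-c1ccc(O[Si](C(C)C)(C(C)C)C(C)C)cc1O[Si](C(C)C)(C(C)C)C(C)C
F6 | step 3 | 2-[2,4-bis(triisopropylsilyloxy)phenyl]furan-3-carbaldehyde | O=Cc1ccoc1-c1ccc(O[Si](C(C)C)(C(C)C)C(C)C)cc1O[Si](C(C)C)(C(C)C)C(C)C
F7 | step 6 | trichloroethene | ClC=C(Cl)Cl
F8 | step 6 | (E)-1,2-dichloro-1-methoxyethene | CO/C(Cl)=C\Cl
F9 | step 6 | lithium methoxyacetylide | [Li]C#COC
A1 | direct plan | 2,4-dimethoxy-6-(methoxymethoxy)-3-(3-methylbut-2-en-1-yl)benzaldehyde | COCOc1cc(OC)c(CC=C(C)C)c(OC)c1C=O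
A2 | direct plan | rac-trans-[3-[2,4-dimethoxy-6-(methoxymethoxy)-3-(3-methylbut-2-en-1-yl)phenyl]oxiran-2-yl][2,4-di(propan-2-yloxy)phenyl]methanone (racemate; one enantiomer drawn) | O=C(c1ccc(OC(C)C)cc1OC(C)C)[C@H]1O[C@@H]1c1c(OCOC)cc(OC)c(CC=C(C)C)c1OC
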